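Early times already argued against the obvious reading: at Monday's first reading the isomer of the product stood at 19%, and it ended at 48%, above the 8.47% of the charge that was other conformer. I took the isomer to grow from other conformer, so starting material had to be refilling it.

| flask | starting material | coupling partner | other conformer | temperature | remark | time |
|---|---|---|---|---|---|---|
| Monday's | 0.40 M (in portions, 3) | 0.42 M | 0.037 M | 30 °C | run made earlier; portions every 4.0 min |  |
| Friday's | 0.40 M (in portions, 3) | 0.42 M | 0.11 M | 41 °C | run made earlier; portions every 4.0 min |  |
| gamma | 0.40 M | 0.420 M | 0.0250 M | 35 °C | everything together at the start | 10 h |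
| beta | 0.40 M (in portions, 3) | 0.420 M | 0.100 M | 35 °C | the portions of starting material follow each other after 4.0 min, the first at the start | 10 h |

| run | time / h | target / % | isomer of the product / % | starting material / % |
|---|---|---|---|---|
| Monday's | 0.333 | 5 | 19 | 59 |
| Monday's | 1.00 | 11 | 38 | 29 |
| Monday's | 2.00 | 10 | 45 | 13 |
| Monday's | 2.50 | 15 | 45 | 10 |
| Monday's | 4.00 | 13 | 46 | 4 |
| Monday's | 5.00 | 15 | 48 | 9 |
| Friday's | 0.417 | 10 | 26 | 33 |
| Friday's | 0.667 | 15 | 29 | 19 |
| Friday's | 1.00 | 14 | 30 | 14 |
| Friday's | 2.00 | 14 | 32 | 10 |
| Friday's | 3.00 | 17 | 36 | 9 |
| Friday's | 5.00 | 18 | 38 | 6 |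

(scatter of a reading: 1.5 percentage points)

- what was read earlier has a scatter of 1.5 percentage points, one standard deviation
- in a conversion other conformer counts as not yet reacted

1. the flask that ends with the higher share of target in all that became target or isomer of the product, or "neither" when 2 percentage points or less lies between them (gamma / beta / neither)
2. share of target in all that became target or isomer of the product, gamma
3. share of target in all that became target or isomer of the product, beta

The coupling partner is the limiting reagent in gamma and beta. I assumed each target and each isomer costs one of it, so its balance comes down to a split, S, target made per isomer made; the asked share is S/(1+S).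

I went through what S needed. The charge of other conformer I did not need closely, given that refilling; Friday's isomer also ended at 38%, above its charged 21.6%. The dosing the runs could not test, both being made in 3 portions, so I assumed I did not need it closely. Nor the time: Monday's ratio went from 0.263 to 0.312, within what a scatter of 1.5 percentage points on small readings allows. Temperature I did need.

Summed over each run's readings, S read 0.286 on Monday and 0.461 on Friday. Taking its logarithm as straight in temperature, I got 0.355 at 35 °C: the selectivity factor, target made per isomer made. That is a share of 26.2% in gamma and in beta alike, a tie.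

The forecast differed: 22% (18% to 27%) for gamma, 29% (25% to 33%) for beta, and beta higher, on the ground that “A distinct conformer feeding the target seems the likelier cause”.

Gamma gave 26.4% and beta 26.1%, inside both ranges, but the choice is neither; as S that is 0.359 and 0.353 against my 0.355.

    starting material ⇌ other conformer (K = 0.150, k = 0.570 min⁻¹, Ea = 82.0 kJ mol⁻¹, ΔH = −21.0 kJ mol⁻¹)
    starting material + coupling partner → target (k = 0.0220 M⁻¹ min⁻¹, Ea = 66.0 kJ mol⁻¹)
    coupling partner + other conformer → isomer of the product (k = 0.420 M⁻¹ min⁻¹, Ea = 49.0 kJ mol⁻¹)
    starting material ⇌ dormant form (K = 5.60, k = 0.0140 min⁻¹, Ea = 97.0 kJ mol⁻¹, ΔH = −18.0 kJ mol⁻¹)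
    2 coupling partner → homo dimer (k = 0.0120 M⁻¹ min⁻¹, Ea = 61.0 kJ mol⁻¹)
    (constants at 35 °C)

In beta, half the turnover to target was done by 0.372 h and to isomer by 0.372 h, while starting material passed to other conformer with a forward half-life of 1.2 min. Dormant form stood at 36.2% after 5.00 h and 33.0% after 10.0 h. For a flask like beta at 20 °C, below both runs, the same line gives S = 0.186, a share of 15.7%; the computed flask gave 14.6%.

The numbers in the tables are calculated for an exercise; noise was put on by code.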